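The route rests on cutting the C2–C3 bond of each dihydrofuran ring (O1–C2–C3–C3a–C7a) and placing a nitrogen atom between the two carbons, which turns both rings into 2,4-diaryl-3,4-dihydro-2H-1,3-benzoxazines. The feature used is that C2 (next to O1 and a 4-oxyphenyl ring) and C3 (doubly benzylic) both carry radical character well. One twofold nitrogen deletion then contracts the two six-membered rings, forms both C2–C3 bonds and hands the C–N configurations on to C3. The precursor is the condensate of a bis(aminophenol) with two aldehyde molecules; its stereocentres come from one sulfinimine, used twice. The Z-alkene is set late from an alkyne.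

Key step: step 10

Abbreviations and locants: TIPS = triisopropylsilyl, TBS = tert-butyldimethylsilyl, MOM = methoxymethyl. C2/C3 belong to the terminal dihydrobenzofuran, which carries the 3,5-dioxyphenyl group. C2′/C3′ belong to the inner one, which carries the styryl group. Ring B is the benzo ring of the terminal unit and ring A that of the inner unit.

Assumption: the two sulfinimine additions follow the established models. These are the closed Mg-chelated transition state for the Grignard reagent in a non-coordinating medium and the open transition state for the aryllithium in THF. The ortho-OMOM group is taken not to override them.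

Step 1
Reactants: 1 5-bromoresorcinol
Product: 2 2-bromo-4,6-dihydroxybenzaldehyde
Conditions: POCl3, DMF, MeCN, 0 °C to rt; then H2O, 50 °C
Reagents that add atoms: N,N-dimethylformamide CN(C)C=O; water O
Why: Vilsmeier–Haack formylation of a resorcinol takes place at C4, ortho to one hydroxyl and para to the other, as it does with orcinol, and the two such positions of 1 are equivalent, so one aldehyde should result.

Step 2
Reactants: 2 2-bromo-4,6-dihydroxybenzaldehyde
Product: 3 2-bromo-6-hydroxy-4-(triisopropylsilyloxy)benzaldehyde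
Conditions: TIPSCl (1.05 equiv), imidazole, CH2Cl2, 0 °C
Reagents that add atoms: triisopropylsilyl chloride CC(C)[Si](Cl)(C(C)C)C(C)C
Why: Selective O-silylation should hit the free and more acidic 4-OH because the 6-OH is held in a hydrogen bond to the aldehyde and is flanked by it.

Step 3
Reactants: 3 2-bromo-6-hydroxy-4-(triisopropylsilyloxy)benzaldehyde
Product: 4 2-bromo-6-(methoxymethoxy)-4-(triisopropylsilyloxy)benzaldehyde
Conditions: MOMCl, i-Pr2NEt, CH2Cl2, 0 °C to reflux
Reagents that add atoms: chloromethyl methyl ether COCCl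
Why: O-alkylation to the MOM acetal masks the remaining phenol against the organometallic steps, and this group falls later in the same acid treatment as the sulfinyl groups.

Step 4
Reactants: 4 2-bromo-6-(methoxymethoxy)-4-(triisopropylsilyloxy)benzaldehyde; 5 (S)-2-methylpropane-2-sulfinamide
Product: 6 (S,E)-N-[2-bromo-6-(methoxymethoxy)-4-(triisopropylsilyloxy)benzylidene]-2-methylpropane-2-sulfinamide
Conditions: Ti(OEt)4 (2 equiv), THF, 65 °C
Reagents that add atoms: none
Why: Titanium(IV)-mediated tert-butanesulfinimine condensation gives the E-aldimine even from 2,6-disubstituted benzaldehydes and leaves the sulfur stereocentre of 5 untouched.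

Step 5
Reactants: 1 5-bromoresorcinol
Product: 7 1-bromo-3,5-bis(triisopropylsilyloxy)benzene
Conditions: TIPSCl (2.3 equiv), imidazole, DMF, rt
Reagents that add atoms: triisopropylsilyl chloride CC(C)[Si](Cl)(C(C)C)C(C)C
Why: Exhaustive O-silylation of the two equivalent phenols gives a base-stable and acid-tolerant aryl bromide for metalation.

Step 6
Reactants: 7 1-bromo-3,5-bis(triisopropylsilyloxy)benzene; 6 (S,E)-sulfinimine
Product: 9 (S)-N-{(R)-[2-bromo-6-(methoxymethoxy)-4-(triisopropylsilyloxy)phenyl][3,5-bis(triisopropylsilyloxy)phenyl]methyl}-2-methylpropane-2-sulfinamide, via arylmagnesium bromide 8 (not isolated)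
Conditions: 7, Mg (I2-activated), THF, 60 °C; then added to 6 in toluene, −48 °C to rt; then H2O
Reagents that add atoms: none
Why: 1,2-Addition of an aryl Grignard reagent to an N-tert-butanesulfinyl aldimine in a non-coordinating medium runs through the closed Mg-chelated six-membered transition state, in which the (S)-sulfinyl group directs the aryl group to the face that makes the new carbon stereocentre (the later C3) R.

Step 7
Reactants: 9 (S,R)-sulfinamide; 6 (S,E)-sulfinimine
Product: 11 bis-sulfinamide with the new ring A/ring B carbinamine carbon S and the older carbon R, via dilithiated sulfinamide 10 (not isolated)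
Conditions: 9, n-BuLi (2.1 equiv), THF, −78 °C; then 6, THF, −78 to −40 °C; then H2O
Reagents that add atoms: none
Why: After N–H deprotonation the bromine–lithium exchange outruns any attack on the anionic sulfinamide, and aryllithium addition to the same sulfinimine in THF follows the open transition state with the documented reversal of facial selectivity, so the second carbon stereocentre (the later C3′) is formed S.

Step 8
Reactants: 11 bis-sulfinamide
Product: 12 bis(aminophenol) with (S)-CH(NH2) between rings A and B and (R)-CH(NH2) between ring B and the 3,5-bis(TIPSO)phenyl ring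
Conditions: HCl (4 M in dioxane), MeOH, 0 °C to rt; then aq NaHCO3
Reagents that add atoms: none
Why: Acidic methanolysis cleaves the N-sulfinyl groups and the aryl MOM acetals together, while aryl TIPS ethers, the aryl bromide and the protonated benzhydrylic C–N stereocentres persist at room temperature.

Step 9
Reactants: 12 bis(aminophenol); 13 4-(tert-butyldimethylsilyloxy)benzaldehyde
Product: 14 bis(2,4-diaryl-3,4-dihydro-2H-1,3-benzoxazine) with 4S in the ring A oxazine and 4R in the ring B oxazine
Conditions: 13 (2.2 equiv), 4 Å molecular sieves, CH2Cl2, rt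
Reagents that add atoms: none
Why: Imine condensation at each amine is followed by 6-endo-trig addition of the neighbouring phenol oxygen to C=N (ring–chain tautomerism), and the two aminal carbons stay epimeric and mobile, which is of no consequence for the next step.

Step 10
Reactants: 14 bis(benzoxazine)
Product: 17 hexasilylated bis(trans-2,3-diaryl-2,3-dihydrobenzofuran) bromide with 2R,3R in the terminal ring and 2′S,3′S in the inner ring, via bis(1,1-diazene) 15 (not isolated), via C2-epimeric bromide mixture 16 (not isolated)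
Conditions: N-(benzyloxy)-N-(pivaloyloxy)-4-(trifluoromethyl)benzamide (2.6 equiv), THF, 45 °C, Ar; then evaporation, TFA (0.2 equiv), CH2Cl2, 0 °C
Reagents that add atoms: none
Why: Proposed new method: each ring nitrogen (N3, or the imine nitrogen of the open tautomer, which recloses once it is substituted) attacks the anomeric amide at nitrogen, pivalate leaves, benzyl 4-(trifluoromethyl)benzoate is expelled, and the cyclic 1,1-diazene 15 loses N2 to a singlet 1,5-biradical whose centres C2 and C4 recombine, so that the ring O1–C2–N3–C4–C4a–C8a becomes O1–C2–C3–C3a–C7a. The closest known reaction type is the nitrogen deletion of bis-benzylic secondary amines with this reagent, together with the stereoretentive contraction of 2,6-diarylpiperidine-derived 1,1-diazenes to 1,2-diarylcyclopentanes, but it has not been shown on N,O-aminals. Both five-membered rings close by intramolecular radical–radical recombination of a tethered biradical, not by a polar exo or endo attack. C3 and C3′ keep the configuration of the C–N carbons because rotation about the conjugated, ortho-flanked aryl–C• bond is slower than collapse of the singlet pair, so the new bond forms on the face that nitrogen vacates. C2 and C2′ emerge as epimer mixtures (16) and are then set trans to C3 and C3′ under thermodynamic control, since catalytic acid reversibly ionises the C2–O1 bond to the 4-silyloxybenzyl cation. The step needs N- over O-amination and recombination in preference to hydrazone formation or cycloreversion to an ortho-quinone methide, which the higher nucleophilicity of nitrogen and the double stabilisation of both radical centres (O1 plus aryl at C2, two aryl groups at C3) should secure, while the bulky TIPS groups shield the resorcinol ring from Friedel–Crafts capture of the C2′ cation.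

Step 11
Reactants: 17 bis(dihydrobenzofuran) bromide; 18 tert-butyl(4-ethynylphenoxy)dimethylsilane
Product: 19 heptasilylated diarylalkyne
Conditions: Pd(PhCN)2Cl2 (5 mol%), P(t-Bu)3 (10 mol%), CuI (5 mol%), i-Pr2NH, dioxane, 40 °C
Reagents that add atoms: none
Why: Sonogashira coupling with a bulky electron-rich phosphine engages the mono-ortho-substituted aryl bromide, which is meta to both oxygen substituents, under mild amine-base conditions that leave silyl ethers and stereocentres alone.

Step 12
Reactants: 19 heptasilylated diarylalkyne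
Product: 20 heptasilylated cis-miyabenol C
Conditions: H2 (1 atm), Lindlar catalyst, quinoline, EtOAc, rt
Reagents that add atoms: none
Why: Lindlar semihydrogenation delivers both hydrogens syn from the poisoned palladium surface and thus sets the Z-alkene, while this catalyst does not hydrogenolyse the benzylic C–O bonds of the dihydrobenzofurans.

Step 13
Reactants: 20 heptasilylated cis-miyabenol C
Product: 21 cis-miyabenol C
Conditions: TBAF (8 equiv), AcOH (8 equiv), THF, 0 °C, Ar, dark
Reagents that add atoms: none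
Why: Buffered fluoride desilylation frees all seven phenols without acid, silyl-protected Z-stilbenes are known to survive it without isomerisation, and any reversible ring opening through a para-quinone methide can only return the more stable trans rings.

Compound list
1 | 5-bromoresorcinol | Oc1cc(O)cc(Br)c1 | starting material
2 | 2-bromo-4,6-dihydroxybenzaldehyde | O=Cc1c(O)cc(O)cc1Br | intermediate
3 | 2-bromo-6-hydroxy-4-(triisopropylsilyloxy)benzaldehyde | O=Cc1c(O)cc(O[Si](C(C)C)(C(C)C)C(C)C)cc1Br | intermediate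
4 | 2-bromo-6-(methoxymethoxy)-4-(triisopropylsilyloxy)benzaldehyde | O=Cc1c(OCOC)cc(O[Si](C(C)C)(C(C)C)C(C)C)cc1Br | intermediate
5 | (S)-2-methylpropane-2-sulfinamide | CC(C)(C)[S@](=O)N | starting material
6 | (S,E)-N-[2-bromo-6-(methoxymethoxy)-4-(triisopropylsilyloxy)benzylidene]-2-methylpropane-2-sulfinamide | Brc1cc(O[Si](C(C)C)(C(C)C)C(C)C)cc(OCOC)c1/C=N/[S@@](=O)C(C)(C)C | intermediate
7 | 1-bromo-3,5-bis(triisopropylsilyloxy)benzene | Brc1cc(O[Si](C(C)C)(C(C)C)C(C)C)cc(O[Si](C(C)C)(C(C)C)C(C)C)c1 | intermediate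
8 | 3,5-bis(triisopropylsilyloxy)phenylmagnesium bromide (not isolated) | Br[Mg]c1cc(O[Si](C(C)C)(C(C)C)C(C)C)cc(O[Si](C(C)C)(C(C)C)C(C)C)c1 | intermediate
9 | (S)-N-{(R)-[2-bromo-6-(methoxymethoxy)-4-(triisopropylsilyloxy)phenyl][3,5-bis(triisopropylsilyloxy)phenyl]methyl}-2-methylpropane-2-sulfinamide | Brc1cc(O[Si](C(C)C)(C(C)C)C(C)C)cc(OCOC)c1[C@@H](c1cc(O[Si](C(C)C)(C(C)C)C(C)C)cc(O[Si](C(C)C)(C(C)C)C(C)C)c1)N[S@@](=O)C(C)(C)C | intermediate
10 | N,C-dilithiated 9, with Li in place of Br and of N–H (not isolated) | [Li]c1cc(O[Si](C(C)C)(C(C)C)C(C)C)cc(OCOC)c1[C@@H](c1cc(O[Si](C(C)C)(C(C)C)C(C)C)cc(O[Si](C(C)C)(C(C)C)C(C)C)c1)N([Li])[S@@](=O)C(C)(C)C | intermediate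
11 | bis-sulfinamide: (S)-N-{(S)-[2-bromo-6-(MOMO)-4-(TIPSO)phenyl][2-{(R)-[3,5-bis(TIPSO)phenyl][((S)-tert-butylsulfinyl)amino]methyl}-3-(MOMO)-5-(TIPSO)phenyl]methyl}-2-methylpropane-2-sulfinamide | Brc1cc(O[Si](C(C)C)(C(C)C)C(C)C)cc(OCOC)c1[C@H](c1cc(O[Si](C(C)C)(C(C)C)C(C)C)cc(OCOC)c1[C@@H](c1cc(O[Si](C(C)C)(C(C)C)C(C)C)cc(O[Si](C(C)C)(C(C)C)C(C)C)c1)N[S@@](=O)C(C)(C)C)N[S@@](=O)C(C)(C)C | intermediate
12 | bis(aminophenol): 2-{(S)-amino[2-{(R)-amino[3,5-bis(TIPSO)phenyl]methyl}-3-hydroxy-5-(TIPSO)phenyl]methyl}-3-bromo-5-(TIPSO)phenol | Brc1cc(O[Si](C(C)C)(C(C)C)C(C)C)cc(O)c1[C@H](c1cc(O[Si](C(C)C)(C(C)C)C(C)C)cc(O)c1[C@@H](c1cc(O[Si](C(C)C)(C(C)C)C(C)C)cc(O[Si](C(C)C)(C(C)C)C(C)C)c1)N)N | intermediate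
13 | 4-(tert-butyldimethylsilyloxy)benzaldehyde | O=Cc1ccc(O[Si](C)(C)C(C)(C)C)cc1 | starting material
14 | (4S)-5-bromo-4-{(4R)-4-[3,5-bis(TIPSO)phenyl]-2-[4-(TBSO)phenyl]-7-(TIPSO)-3,4-dihydro-2H-1,3-benzoxazin-5-yl}-2-[4-(TBSO)phenyl]-7-(TIPSO)-3,4-dihydro-2H-1,3-benzoxazine, epimeric at both aminal carbons C2 and in equilibrium with the open imine–phenol forms | Brc2cc(O[Si](C(C)C)(C(C)C)C(C)C)cc3c2[C@H](c2cc(O[Si](C(C)C)(C(C)C)C(C)C)cc4c2[C@@H](c2cc(O[Si](C(C)C)(C(C)C)C(C)C)cc(O[Si](C(C)C)(C(C)C)C(C)C)c2)NC(c2ccc(O[Si](C)(C)C(C)(C)C)cc2)O4)NC(c2ccc(O[Si](C)(C)C(C)(C)C)cc2)O3 | intermediate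
15 | bis(1,1-diazene) of 14, with each N3 carrying a terminal nitrene-type nitrogen (not isolated) | Brc2cc(O[Si](C(C)C)(C(C)C)C(C)C)cc3c2[C@H](c2cc(O[Si](C(C)C)(C(C)C)C(C)C)cc4c2[C@@H](c2cc(O[Si](C(C)C)(C(C)C)C(C)C)cc(O[Si](C(C)C)(C(C)C)C(C)C)c2)[N+](=[N-])C(c2ccc(O[Si](C)(C)C(C)(C)C)cc2)O4)[N+](=[N-])C(c2ccc(O[Si](C)(C)C(C)(C)C)cc2)O3 | intermediate
16 | bis(dihydrobenzofuran) bromide with 3R and 3′S fixed, epimeric at C2 and C2′ (not isolated) | Brc2cc(O[Si](C(C)C)(C(C)C)C(C)C)cc3c2[C@H](c2cc(O[Si](C(C)C)(C(C)C)C(C)C)cc4c2[C@@H](c2cc(O[Si](C(C)C)(C(C)C)C(C)C)cc(O[Si](C(C)C)(C(C)C)C(C)C)c2)C(c2ccc(O[Si](C)(C)C(C)(C)C)cc2)O4)C(c2ccc(O[Si](C)(C)C(C)(C)C)cc2)O3 | intermediate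
17 | (2S,3S)-4-bromo-3-{(2R,3R)-3-[3,5-bis(TIPSO)phenyl]-2-[4-(TBSO)phenyl]-6-(TIPSO)-2,3-dihydrobenzofuran-4-yl}-2-[4-(TBSO)phenyl]-6-(TIPSO)-2,3-dihydrobenzofuran | Brc2cc(O[Si](C(C)C)(C(C)C)C(C)C)cc3c2[C@H](c2cc(O[Si](C(C)C)(C(C)C)C(C)C)cc4c2[C@@H](c2cc(O[Si](C(C)C)(C(C)C)C(C)C)cc(O[Si](C(C)C)(C(C)C)C(C)C)c2)[C@H](c2ccc(O[Si](C)(C)C(C)(C)C)cc2)O4)[C@@H](c2ccc(O[Si](C)(C)C(C)(C)C)cc2)O3 | intermediate
18 | tert-butyl(4-ethynylphenoxy)dimethylsilane | C#Cc1ccc(O[Si](C)(C)C(C)(C)C)cc1 | starting material
19 | analogue of 17 with a [4-(TBSO)phenyl]ethynyl group in place of Br (2R,3R,2′S,3′S) | CC(C)(C)[Si](C)(C)Oc1ccc(C#Cc2cc(O[Si](C(C)C)(C(C)C)C(C)C)cc3c2[C@H](c2cc(O[Si](C(C)C)(C(C)C)C(C)C)cc4c2[C@@H](c2cc(O[Si](C(C)C)(C(C)C)C(C)C)cc(O[Si](C(C)C)(C(C)C)C(C)C)c2)[C@H](c2ccc(O[Si](C)(C)C(C)(C)C)cc2)O4)[C@@H](c2ccc(O[Si](C)(C)C(C)(C)C)cc2)O3)cc1 | intermediate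
20 | heptasilylated cis-miyabenol C, a (Z)-stilbene (2R,3R,2′S,3′S) | CC(C)(C)[Si](C)(C)Oc1ccc(/C=C\c2cc(O[Si](C(C)C)(C(C)C)C(C)C)cc3c2[C@H](c2cc(O[Si](C(C)C)(C(C)C)C(C)C)cc4c2[C@@H](c2cc(O[Si](C(C)C)(C(C)C)C(C)C)cc(O[Si](C(C)C)(C(C)C)C(C)C)c2)[C@H](c2ccc(O[Si](C)(C)C(C)(C)C)cc2)O4)[C@@H](c2ccc(O[Si](C)(C)C(C)(C)C)cc2)O3)cc1 | intermediate
21 | cis-miyabenol C | Oc1ccc(/C=C\c2cc(O)cc3c2[C@H](c2cc(O)cc4c2[C@@H](c2cc(O)cc(O)c2)[C@H](c2ccc(O)cc2)O4)[C@@H](c2ccc(O)cc2)O3)cc1 | target

Total step count: 13. Longest linear sequence: 12 steps (steps 1–4 and 6–13).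

Steps most likely to fail

(i) Step 10, the twofold nitrogen deletion.
- What may go wrong: amination of the two hindered nitrogens may be slow. The open imine–phenol tautomers may drift into O-amination or hydrolysis. The diazene may leak into cycloreversion, with loss of the C3 or C3′ configuration. The second deletion may stay incomplete.
- Fallback: it uses known chemistry, sets out from 3 and comes back at 17. Phenol 3 is acylated with Boc2O/DMAP to tert-butyl 3-bromo-2-formyl-5-(triisopropylsilyloxy)phenyl carbonate F1.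
- First annulation: one equivalent of Grignard reagent 8 is added to F1. This triggers the known alkoxide-to-phenoxide carbonate transfer and elimination to the ortho-quinone methide stage. That species is intercepted in the same flask, in a formal [4+1] annulation, by the benzylide generated with LiHMDS from (2R,5R)-1-[4-(tert-butyldimethylsilyloxy)benzyl]-2,5-dimethylthiolan-1-ium tetrafluoroborate F2. F2 is made from the C2-symmetric sulfide, 4-(tert-butyldimethylsilyloxy)benzyl bromide and AgBF4. The product is (2R,3R)-4-bromo-3-[3,5-bis(TIPSO)phenyl]-2-[4-(TBSO)phenyl]-6-(TIPSO)-2,3-dihydrobenzofuran F3.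
- Second annulation: bromine–lithium exchange on F3 is followed by addition to a second portion of F1. The ylide of the enantiomeric salt (2S,5S)-1-[4-(tert-butyldimethylsilyloxy)benzyl]-2,5-dimethylthiolan-1-ium tetrafluoroborate F4 then intercepts the quinone methide and gives 17.
- Stereocontrol: the absolute sense of each ring then rests on the sulfide. Which enantiomer serves which ring has to be settled by experiment.

(ii) Step 7, the dianion addition.
- What may go wrong: aggregation and steric shielding of the dilithiated nucleophile may slow the addition. Bromine–lithium scrambling with 6, protonation of the aryllithium, or poor facial selectivity from a mismatch between chiral nucleophile and auxiliary may then take over.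
- Fallback: it sets out from 9 and comes back at 11. Miyaura borylation of 9 (Pd(dppf)Cl2, B2pin2, KOAc, dioxane) gives the pinacol boronate of 9 F5.
- Return to the route: F5 is added to sulfinimine 6 by the known rhodium(I)-catalysed addition of aryl boron reagents to N-tert-butanesulfinyl aldimines. No strong base is involved. A non-chelated addition mode is expected, with the same facial sense as for the aryllithium.

(iii) Step 12, the semihydrogenation.
- What may go wrong: the alkene may be over-reduced to the saturated bridge. The reaction may stall because neighbouring silyl ethers shield the alkyne. The alkene may drift from Z to E on the catalyst.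
- Fallback: it sets out from 17 (with 18) and comes back at 20, bypassing 19. Rhodium-catalysed trans-hydroboration of 18 with pinacolborane gives (Z)-2-[4-(tert-butyldimethylsilyloxy)styryl]-4,4,5,5-tetramethyl-1,3,2-dioxaborolane F6.
- Return to the route: F6 is joined to 17 by a stereoretentive Suzuki–Miyaura coupling (Pd(OAc)2, SPhos, K3PO4, THF/H2O).

Further compounds
F1 | step 10 | tert-butyl 3-bromo-2-formyl-5-(triisopropylsilyloxy)phenyl carbonate | O=Cc1c(OC(=O)OC(C)(C)C)cc(O[Si](C(C)C)(C(C)C)C(C)C)cc1Br
F2 | step 10 | (2R,5R)-1-[4-(tert-butyldimethylsilyloxy)benzyl]-2,5-dimethylthiolan-1-ium tetrafluoroborate | C[C@@H]1CC[C@@H](C)[S+]1Cc1ccc(O[Si](C)(C)C(C)(C)C)cc1.F[B-](F)(F)F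
F3 | step 10 | (2R,3R)-4-bromo-3-[3,5-bis(triisopropylsilyloxy)phenyl]-2-[4-(tert-butyldimethylsilyloxy)phenyl]-6-(triisopropylsilyloxy)-2,3-dihydrobenzofuran | Brc2cc(O[Si](C(C)C)(C(C)C)C(C)C)cc4c2[C@@H](c2cc(O[Si](C(C)C)(C(C)C)C(C)C)cc(O[Si](C(C)C)(C(C)C)C(C)C)c2)[C@H](c2ccc(O[Si](C)(C)C(C)(C)C)cc2)O4
F4 | step 10 | (2S,5S)-1-[4-(tert-butyldimethylsilyloxy)benzyl]-2,5-dimethylthiolan-1-ium tetrafluoroborate | C[C@H]1CC[C@H](C)[S+]1Cc1ccc(O[Si](C)(C)C(C)(C)C)cc1.F[B-](F)(F)F
F5 | step 7 | pinacol boronate of 9 (Bpin in place of Br, carbon R, sulfur S) | CC1(C)OB(OC1(C)C)c1cc(O[Si](C(C)C)(C(C)C)C(C)C)cc(OCOC)c1[C@@H](c1cc(O[Si](C(C)C)(C(C)C)C(C)C)cc(O[Si](C(C)C)(C(C)C)C(C)C)c1)N[S@@](=O)C(C)(C)C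
F6 | step 12 | (Z)-2-[4-(tert-butyldimethylsilyloxy)styryl]-4,4,5,5-tetramethyl-1,3,2-dioxaborolane | CC1(C)OB(OC1(C)C)/C=C\c1ccc(O[Si](C)(C)C(C)(C)C)cc1
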